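**Retrosynthetic overview**

1. Numbering: C1 is the ring CH carrying the side chain, C2/C3 are the β/α carbons of the butenolide, C4/C5 the cyclopropane CH, C6 the CHMe, C7 the CH2 and C8 the CHOH. C2=C3 belongs to both the five- and the eight-membered ring. Without it, one eleven-membered ring remains (C2, lactone CH2, O, C=O, C3, C4, C5, C6, C7, C8, C1), and the route rests on this feature.
2. The last C–C bond is C2=C3. It is made by a transannular Horner–Wadsworth–Emmons olefination of the eleven-membered keto phosphonate lactone, and desilylation follows.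
3. The macrolactone is closed at the CH2–O bond from a bromomethyl ketone acid. The bromomethyl ketone comes from an alkyne, so no enolate chemistry is needed once the acetate, the phosphonoacetate and the C1 centre are present.
4. A ketone aldol for C1–C8 would enolise at the wrong α-carbon, so this bond is made by an anti-selective allenylindium addition of a propargylic mesylate to a cyclopropane aldehyde. The mesylate comes from an Evans syn aldol. The aldehyde comes from a Charette cyclopropanation, a catalytic asymmetric methyl conjugate addition and an early enolate phosphorylation.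
5. Order of ring formation: cyclopropane, then the eleven-membered lactone, then butenolide and cyclooctene together.

Key step: step 24

Assumption 1: the phosphonate-bearing carbon C3 is formed and carried as a mixture of epimers. Both converge in the olefination, so C3 is drawn without configuration.
Assumption 2: the sense of induction in the copper/Josiphos methyl addition is assigned by analogy with linear (E)-enethioates. If the cyclopropyl substrate responds in the opposite sense, the antipodal ligand is used.

**Route**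

Step 1
Reactants: 1 bromoacetyl bromide; 2 ethanethiol
Product: 3 S-ethyl 2-bromoethanethioate
Conditions: pyridine, CH2Cl2, −20 → 0 °C
Reagents that add atoms: none
Why: Thioesterification by acyl substitution, in which the acyl bromide reacts with the thiol far faster than the α-CH2Br group, so only the C(=O)–S bond should form.

Step 2
Reactants: 3 S-ethyl 2-bromoethanethioate; 4 triphenylphosphine
Product: 6 S-ethyl 2-(triphenyl-λ5-phosphanylidene)ethanethioate, via phosphonium bromide 5 (not isolated)
Conditions: toluene, rt; then aq. Na2CO3, CH2Cl2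
Reagents that add atoms: none
Why: SN2 quaternisation of the phosphine followed by deprotonation of the acidic CH2 gives the stabilised Wittig ylide.

Step 3
Reactants: 7 prop-2-yn-1-ol; 8 tert-butyl diazoacetate
Product: 9 tert-butyl 5-hydroxypent-3-ynoate
Conditions: CuI (5 mol %), MeCN, rt, slow addition of 8
Reagents that add atoms: none
Why: Copper-catalysed coupling of a terminal alkyne with a diazoester forms the C(sp)–CH2 bond without base, so the 3-alkynoate should not isomerise to the allenoate and the free hydroxyl is tolerated.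

Step 4
Reactants: 9 tert-butyl 5-hydroxypent-3-ynoate
Product: 10 tert-butyl (Z)-5-hydroxypent-3-enoate
Conditions: H2 (1 atm), Pd/CaCO3 poisoned with Pb(OAc)2, quinoline, EtOAc, rt
Reagents that add atoms: none
Why: Lindlar semihydrogenation adds H2 syn and stops at the (Z)-alkene, which fixes the later cis relationship of C4 and C5.

Step 5
Reactants: 10 tert-butyl (Z)-5-hydroxypent-3-enoate
Product: 11 tert-butyl 2-[(1S,2S)-2-(hydroxymethyl)cyclopropyl]acetate
Conditions: Et2Zn, CH2I2, DME, CH2Cl2, −10 °C; (4R,5R)-2-butyl-N,N,N′,N′-tetramethyl-1,3,2-dioxaborolane-4,5-dicarboxamide (1.2 equiv), −10 °C → rt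
Reagents that add atoms: diiodomethane, ICI
Why: Charette asymmetric Simmons–Smith cyclopropanation, in which the zinc alkoxide bound to the (R,R)-dioxaborolane directs stereospecific methylene transfer to one alkene face and so sets C4 and C5 (cis from the Z-alkene, absolute sense from the ligand).

Step 6
Reactants: 11 tert-butyl 2-[(1S,2S)-2-(hydroxymethyl)cyclopropyl]acetate; 6 S-ethyl 2-(triphenyl-λ5-phosphanylidene)ethanethioate
Product: 13 tert-butyl 2-{(1S,2S)-2-[(E)-3-(ethylsulfanyl)-3-oxoprop-1-enyl]cyclopropyl}acetate, via cyclopropanecarbaldehyde 12 (not isolated)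
Conditions: TEMPO (10 mol %), PhI(OAc)2, CH2Cl2, rt; then 6, rt
Reagents that add atoms: none
Why: TEMPO/PhI(OAc)2 oxidation followed in the same flask by Wittig olefination with the stabilised ylide should give the (E)-enethioate without isolating the epimerisable cis-cyclopropanecarbaldehyde.

Step 7
Reactants: 13 tert-butyl 2-{(1S,2S)-2-[(E)-3-(ethylsulfanyl)-3-oxoprop-1-enyl]cyclopropyl}acetate
Product: 14 tert-butyl 2-{(1S,2R)-2-[(2S)-4-(ethylsulfanyl)-4-oxobutan-2-yl]cyclopropyl}acetate
Conditions: MeMgBr (1.3 equiv), CuBr·SMe2 (2 mol %), (R,Sp)-Josiphos [(R)-1-{(Sp)-2-(diphenylphosphino)ferrocenyl}ethyldicyclohexylphosphine] (2.4 mol %), t-BuOMe, −75 °C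
Reagents that add atoms: methylmagnesium bromide, C[Mg]Br
Why: Copper/Josiphos-catalysed asymmetric conjugate addition of MeMgBr to an α,β-unsaturated thioester sets C6 under catalyst control, and the tert-butyl ester is inert at this temperature.

Step 8
Reactants: 14 tert-butyl 2-{(1S,2R)-2-[(2S)-4-(ethylsulfanyl)-4-oxobutan-2-yl]cyclopropyl}acetate
Product: 15 tert-butyl 2-{(1S,2R)-2-[(2S)-4-oxobutan-2-yl]cyclopropyl}acetate
Conditions: Et3SiH (3 equiv), Pd/C (5 mol %), acetone, rt
Reagents that add atoms: none
Why: Fukuyama reduction of the thioester stops at the aldehyde under neutral conditions and leaves the ester and the cyclopropane untouched.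

Step 9
Reactants: 15 tert-butyl 2-{(1S,2R)-2-[(2S)-4-oxobutan-2-yl]cyclopropyl}acetate
Product: 16 tert-butyl 2-{(1S,2R)-2-[(2S)-4,4-dimethoxybutan-2-yl]cyclopropyl}acetate
Conditions: HC(OMe)3, PPTS (5 mol %), MeOH, rt
Reagents that add atoms: trimethyl orthoformate, COC(OC)OC
Why: Acid-catalysed acetalisation masks C8, so the tert-butyl ester is the only enolisable carbonyl group in the next step.

Step 10
Reactants: 16 tert-butyl 2-{(1S,2R)-2-[(2S)-4,4-dimethoxybutan-2-yl]cyclopropyl}acetate; 17 diethyl chlorophosphate
Product: 19 tert-butyl 2-(diethoxyphosphoryl)-2-{(1R,2R)-2-[(2S)-4,4-dimethoxybutan-2-yl]cyclopropyl}acetate (C3 epimers), via lithium enolate 18 (not isolated)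
Conditions: LDA (2.2 equiv), THF, −78 °C; 17 (1.1 equiv), −78 → 0 °C; aq. NH4Cl
Reagents that add atoms: lithium diisopropylamide, [Li+].CC(C)[N-]C(C)C (lithium in 18 only)
Why: Enolate phosphorylation, in which the second equivalent of LDA moves any O-phosphorylated ketene acetal to the C-phosphonate by 1,3-phosphoryl migration and holds the product as its anion; the new C3 centre is a mixture that step 24 erases.

Step 11
Reactants: 19 tert-butyl 2-(diethoxyphosphoryl)-2-{(1R,2R)-2-[(2S)-4,4-dimethoxybutan-2-yl]cyclopropyl}acetate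
Product: 20 tert-butyl 2-(diethoxyphosphoryl)-2-{(1R,2R)-2-[(2S)-4-oxobutan-2-yl]cyclopropyl}acetate (C3 epimers)
Conditions: PPTS (20 mol %), acetone–H2O 9:1, 45 °C
Reagents that add atoms: water, O
Why: Mild acid hydrolysis of the dimethyl acetal frees the C8 aldehyde without base, so tert-butyl ester, phosphonate and the acidic C3–H stay untouched.

Step 12
Reactants: 21 5-bromo-2-methylpent-2-ene; 22 diethyl malonate
Product: 23 diethyl 2-(4-methylpent-3-enyl)malonate
Conditions: NaH, THF–DMF, 0 → 60 °C
Reagents that add atoms: none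
Why: Malonic ester alkylation by SN2 displacement of the primary bromide with sodiomalonate.

Step 13
Reactants: 23 diethyl 2-(4-methylpent-3-enyl)malonate
Product: 25 6-methylhept-5-enoic acid, via malonic acid 24 (not isolated)
Conditions: KOH, EtOH–H2O, reflux; HCl to pH 1; neat, 150 °C
Reagents that add atoms: potassium hydroxide, [K+].[OH-]
Why: Saponification and thermal decarboxylation complete the malonic ester synthesis.

Step 14
Reactants: 25 6-methylhept-5-enoic acid; 26 (S)-4-benzyl-1,3-oxazolidin-2-one
Product: 28 (S)-4-benzyl-3-(6-methylhept-5-enoyl)-1,3-oxazolidin-2-one, via mixed pivalic anhydride 27 (not isolated)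
Conditions: PivCl, Et3N, THF, −20 °C; then 26, LiCl, −20 °C → rt
Reagents that add atoms: pivaloyl chloride, CC(C)(C)C(=O)Cl (atoms in 27 only)
Why: N-acylation of the oxazolidinone through the mixed anhydride takes place at the less hindered carbonyl group.

Step 15
Reactants: 28 (S)-4-benzyl-3-(6-methylhept-5-enoyl)-1,3-oxazolidin-2-one; 29 3-(trimethylsilyl)prop-2-ynal
Product: 31 (4S)-4-benzyl-3-[(2S,3S)-3-hydroxy-2-(4-methylpent-3-enyl)-5-(trimethylsilyl)pent-4-ynoyl]-1,3-oxazolidin-2-one, via dibutylboron Z-enolate 30 (not isolated)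
Conditions: Bu2BOTf, Et3N, CH2Cl2, −78 → 0 °C; 29, −78 → 0 °C; H2O2, MeOH, pH 7 buffer
Reagents that add atoms: dibutylboron triflate, CCCCB(CCCC)OS(=O)(=O)C(F)(F)F (atoms in 30 only)
Why: Evans syn aldol, in which the (Z)-boron enolate reacts through a Zimmerman–Traxler chair on the face opposite the benzyl group and sets the side-chain centre and the C1 carbinol as the syn (2S,3S) pair.

Step 16
Reactants: 31 the aldol imide
Product: 32 (2R,3S)-2-(4-methylpent-3-enyl)-5-(trimethylsilyl)pent-4-yne-1,3-diol
Conditions: LiBH4, MeOH (1 equiv), Et2O, 0 °C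
Reagents that add atoms: none
Why: Reductive cleavage of the imide releases the auxiliary and gives the primary alcohol without touching the alkyne, the alkene or the two stereocentres.

Step 17
Reactants: 32 (2R,3S)-2-(4-methylpent-3-enyl)-5-(trimethylsilyl)pent-4-yne-1,3-diol
Product: 33 (2R,3S)-3-hydroxy-2-(4-methylpent-3-enyl)-5-(trimethylsilyl)pent-4-ynyl acetate
Conditions: AcCl (1.05 equiv), 2,4,6-collidine, CH2Cl2, −78 °C
Reagents that add atoms: acetyl chloride, CC(=O)Cl
Why: Selective acylation, because at low temperature the unhindered primary hydroxyl is acetylated much faster than the branched propargylic one.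

Step 18
Reactants: 33 (2R,3S)-3-hydroxy-2-(4-methylpent-3-enyl)-5-(trimethylsilyl)pent-4-ynyl acetate
Product: 34 (2R,3S)-3-(methylsulfonyloxy)-2-(4-methylpent-3-enyl)-5-(trimethylsilyl)pent-4-ynyl acetate
Conditions: MsCl, Et3N, CH2Cl2, −78 °C; used crude
Reagents that add atoms: methanesulfonyl chloride, CS(=O)(=O)Cl
Why: O-sulfonylation leaves the C–O bond intact, so the C1 configuration is retained and the leaving group for the palladium step is in place.

Step 19
Reactants: 34 the propargylic mesylate; 20 the phosphonoacetate aldehyde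
Product: 36 tert-butyl 2-(diethoxyphosphoryl)-2-{(1R,2R)-2-[(2S,4S,5R,6S)-6-(acetoxymethyl)-4-hydroxy-10-methyl-5-[(trimethylsilyl)ethynyl]undec-9-en-2-yl]cyclopropyl}acetate, via allenylindium species 35 (not isolated)
Conditions: Pd(dppf)Cl2 (5 mol %), InI (1.5 equiv), THF–HMPA 3:1, rt
Reagents that add atoms: indium monoiodide, [In]I (atoms in 35 only)
Why: Marshall-type propargylation, in which zerovalent palladium displaces the mesylate anti and InI transmetalates with retention to the non-basic (M)-allenylindium; this adds to the aldehyde through a cyclic SE2′ transition state, so C8 replaces the mesylate at C1 with net inversion and the aldehyde chain lies anti to the C1 substituent (anti C1/C8), while acetate and acidic phosphonoacetate are tolerated.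

Step 20
Reactants: 36 the homopropargylic alcohol
Product: 38 2-(diethoxyphosphoryl)-2-{(1R,2R)-2-[(2S,4S,5R,6S)-6-(acetoxymethyl)-10-methyl-4-(triethylsilyloxy)-5-[(trimethylsilyl)ethynyl]undec-9-en-2-yl]cyclopropyl}acetic acid, via triethylsilyl ester 37 (not isolated)
Conditions: TESOTf (4 equiv), 2,6-lutidine (6 equiv), CH2Cl2, 0 °C → rt; then pH 7 phosphate buffer–THF, rt
Reagents that add atoms: triethylsilyl triflate, CC[Si](CC)(CC)OS(=O)(=O)C(F)(F)F
Why: Silyl triflate/lutidine silylates the C8 hydroxyl and, in excess, turns the tert-butyl ester into the silyl ester with loss of isobutene, and only the labile silyl ester is hydrolysed by the buffered work-up.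

Step 21
Reactants: 38 the alkynylsilane acid
Product: 39 2-(diethoxyphosphoryl)-2-{(1R,2R)-2-[(2S,4S,5R,6S)-6-(acetoxymethyl)-5-(bromoethynyl)-10-methyl-4-(triethylsilyloxy)undec-9-en-2-yl]cyclopropyl}acetic acid
Conditions: NBS (1.15 equiv), AgNO3 (10 mol %), dry acetone, rt, dark
Reagents that add atoms: N-bromosuccinimide, O=C1CCC(=O)N1Br
Why: Silver-catalysed bromodesilylation of the alkynylsilane is much faster than attack of NBS on the trisubstituted alkene in dry acetone.

Step 22
Reactants: 39 the bromoalkyne acid
Product: 40 2-(diethoxyphosphoryl)-2-{(1R,2R)-2-[(2S,4S,5S,6S)-6-(acetoxymethyl)-5-(2-bromoacetyl)-10-methyl-4-(triethylsilyloxy)undec-9-en-2-yl]cyclopropyl}acetic acid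
Conditions: (XPhos)AuNTf2 (3 mol %), H2O (5 equiv), 1,2-dichloroethane, rt
Reagents that add atoms: water, O
Why: Gold-catalysed hydration of a 1-bromoalkyne, in which the halogen polarises the gold-bound alkyne so that water attacks the internal carbon C2, giving the bromomethyl ketone under neutral conditions that cannot epimerise C1.

Step 23
Reactants: 40 the bromomethyl ketone acid
Product: 41 eleven-membered keto phosphonate macrolactone, C8 triethylsilyl ether (ketone at C2, phosphonate on C3; C1 S, C4 R, C5 R, C6 S, C8 S, side chain S)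
Conditions: CsHCO3 (3 equiv), DMF, 1 mM, syringe-pump addition over 12 h, 35 °C
Reagents that add atoms: none
Why: Macrolactonisation by intramolecular carboxylate alkylation at high dilution; the very SN2-reactive α-bromo ketone and the turn imposed by the cis-cyclopropane favour ring closure, and bicarbonate is too weak to deprotonate C3 or C1.

Step 24
Reactants: 41 the eleven-membered keto phosphonate macrolactone
Product: 42 C8-O-triethylsilyl ether of the target (butenolide fused to the eight-membered ring)
Conditions: LiCl (10 equiv), i-Pr2NEt (5 equiv), MeCN, 5 mM, rt → 45 °C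
Reagents that add atoms: none
Why: Lithium chelation of the phosphoryl and lactone carbonyl oxygens acidifies C3–H enough for the amine to form the phosphonate carbanion, which adds across the ring to the C2 ketone and, through the oxaphosphetane, expels diethyl phosphate to leave the tetrasubstituted C2=C3 alkene. The closest known reaction is the intramolecular Horner–Wadsworth–Emmons butenolide annulation of α-(phosphonoacetoxy) ketones under Masamune–Roush conditions, applied here to a substrate whose reacting carbons are also joined through C4–C8 and C1. The butenolide closes 5-exo-trig (C3, C=O, O, CH2, C2), and the same bond closes the eight-membered carbocycle (formally 8-exo-trig) as the remainder of the macrocycle, so no open chain has to cyclise end to end. No stereocentre is created, since both C3 epimers give the same carbanion and the five-membered lactone allows only the ring-cis alkene. The step needs deprotonation at C3 alone: C1–H is a hindered, singly activated tertiary position that the amine should not remove, which preserves C1 and prevents E1cB loss of the C8 silyloxy group, while reversible enolisation at the O–CH2 group is harmless. Moderate dilution suppresses intermolecular olefination.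

Step 25
Reactants: 42 the C8-O-triethylsilyl ether
Product: 43 the target, CNP0267808.2
Conditions: HF·pyridine, pyridine, THF, 0 °C → rt
Reagents that add atoms: none
Why: Buffered fluoride desilylation cleaves the secondary triethylsilyl ether and leaves acetate, butenolide, cyclopropane and trisubstituted alkene intact.

**Compound list**

1 | bromoacetyl bromide | BrCC(=O)Br | starting material
2 | ethanethiol | CCS | starting material
3 | S-ethyl 2-bromoethanethioate | CCSC(=O)CBr | intermediate
4 | triphenylphosphine | c1ccc(cc1)P(c1ccccc1)c1ccccc1 | starting material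
5 | [2-(ethylsulfanyl)-2-oxoethyl]triphenylphosphonium bromide | CCSC(=O)C[P+](c1ccccc1)(c1ccccc1)c1ccccc1.[Br-] | intermediate
6 | S-ethyl 2-(triphenyl-λ5-phosphanylidene)ethanethioate | CCSC(=O)C=P(c1ccccc1)(c1ccccc1)c1ccccc1 | intermediate
7 | prop-2-yn-1-ol | C#CCO | starting material
8 | tert-butyl diazoacetate | CC(C)(C)OC(=O)C=[N+]=[N-] | starting material
9 | tert-butyl 5-hydroxypent-3-ynoate | OCC#CCC(=O)OC(C)(C)C | intermediate
10 | tert-butyl (Z)-5-hydroxypent-3-enoate | OC/C=C\CC(=O)OC(C)(C)C | intermediate
11 | tert-butyl 2-[(1S,2S)-2-(hydroxymethyl)cyclopropyl]acetate | OC[C@H]1C[C@H]1CC(=O)OC(C)(C)C | intermediate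
12 | tert-butyl 2-[(1S,2S)-2-formylcyclopropyl]acetate | O=C[C@H]1C[C@H]1CC(=O)OC(C)(C)C | intermediate
13 | tert-butyl 2-{(1S,2S)-2-[(E)-3-(ethylsulfanyl)-3-oxoprop-1-enyl]cyclopropyl}acetate | CCSC(=O)/C=C/[C@H]1C[C@H]1CC(=O)OC(C)(C)C | intermediate
14 | tert-butyl 2-{(1S,2R)-2-[(2S)-4-(ethylsulfanyl)-4-oxobutan-2-yl]cyclopropyl}acetate | CCSC(=O)C[C@H](C)[C@H]1C[C@H]1CC(=O)OC(C)(C)C | intermediate
15 | tert-butyl 2-{(1S,2R)-2-[(2S)-4-oxobutan-2-yl]cyclopropyl}acetate | O=CC[C@H](C)[C@H]1C[C@H]1CC(=O)OC(C)(C)C | intermediate
16 | tert-butyl 2-{(1S,2R)-2-[(2S)-4,4-dimethoxybutan-2-yl]cyclopropyl}acetate | COC(OC)C[C@H](C)[C@H]1C[C@H]1CC(=O)OC(C)(C)C | intermediate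
17 | diethyl chlorophosphate | CCOP(=O)(Cl)OCC | starting material
18 | lithium enolate of 16 | COC(OC)C[C@H](C)[C@H]1C[C@H]1C=C([O-])OC(C)(C)C.[Li+] | intermediate
19 | tert-butyl 2-(diethoxyphosphoryl)-2-{(1R,2R)-2-[(2S)-4,4-dimethoxybutan-2-yl]cyclopropyl}acetate | COC(OC)C[C@H](C)[C@H]1C[C@H]1C(P(=O)(OCC)OCC)C(=O)OC(C)(C)C | intermediate
20 | tert-butyl 2-(diethoxyphosphoryl)-2-{(1R,2R)-2-[(2S)-4-oxobutan-2-yl]cyclopropyl}acetate | O=CC[C@H](C)[C@H]1C[C@H]1C(P(=O)(OCC)OCC)C(=O)OC(C)(C)C | intermediate
21 | 5-bromo-2-methylpent-2-ene | CC(C)=CCCBr | starting material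
22 | diethyl malonate | CCOC(=O)CC(=O)OCC | starting material
23 | diethyl 2-(4-methylpent-3-enyl)malonate | CCOC(=O)C(CCC=C(C)C)C(=O)OCC | intermediate
24 | 2-(4-methylpent-3-enyl)malonic acid | OC(=O)C(CCC=C(C)C)C(=O)O | intermediate
25 | 6-methylhept-5-enoic acid | CC(C)=CCCCC(=O)O | intermediate
26 | (S)-4-benzyl-1,3-oxazolidin-2-one | O=C1N[C@@H](Cc2ccccc2)CO1 | starting material
27 | 6-methylhept-5-enoic pivalic anhydride | CC(C)=CCCCC(=O)OC(=O)C(C)(C)C | intermediate
28 | (S)-4-benzyl-3-(6-methylhept-5-enoyl)-1,3-oxazolidin-2-one | CC(C)=CCCCC(=O)N1[C@@H](Cc2ccccc2)COC1=O | intermediate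
29 | 3-(trimethylsilyl)prop-2-ynal | C[Si](C)(C)C#CC=O | starting material
30 | dibutylboron (Z)-enolate of 28 | CCCCB(CCCC)O/C(=C\CCC=C(C)C)N1[C@@H](Cc2ccccc2)COC1=O | intermediate
31 | (4S)-4-benzyl-3-[(2S,3S)-3-hydroxy-2-(4-methylpent-3-enyl)-5-(trimethylsilyl)pent-4-ynoyl]-1,3-oxazolidin-2-one | O=C1OC[C@H](Cc2ccccc2)N1C(=O)[C@@H](CCC=C(C)C)[C@H](O)C#C[Si](C)(C)C | intermediate
32 | (2R,3S)-2-(4-methylpent-3-enyl)-5-(trimethylsilyl)pent-4-yne-1,3-diol | OC[C@@H](CCC=C(C)C)[C@H](O)C#C[Si](C)(C)C | intermediate
33 | (2R,3S)-3-hydroxy-2-(4-methylpent-3-enyl)-5-(trimethylsilyl)pent-4-ynyl acetate | CC(=O)OC[C@@H](CCC=C(C)C)[C@H](O)C#C[Si](C)(C)C | intermediate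
34 | (2R,3S)-3-(methylsulfonyloxy)-2-(4-methylpent-3-enyl)-5-(trimethylsilyl)pent-4-ynyl acetate | CC(=O)OC[C@@H](CCC=C(C)C)[C@H](OS(C)(=O)=O)C#C[Si](C)(C)C | intermediate
35 | (M)-allenylindium iodide methanesulfonate derived from 34 | CS(=O)(=O)O[In](I)C([Si](C)(C)C)=[C@]=C([H])[C@@H](COC(C)=O)CCC=C(C)C | intermediate
36 | anti homopropargylic alcohol, tert-butyl phosphonoacetate | CC(=O)OC[C@@H](CCC=C(C)C)[C@H](C#C[Si](C)(C)C)[C@@H](O)C[C@H](C)[C@H]1C[C@H]1C(P(=O)(OCC)OCC)C(=O)OC(C)(C)C | intermediate
37 | C8 triethylsilyl ether, triethylsilyl ester | CC(=O)OC[C@@H](CCC=C(C)C)[C@H](C#C[Si](C)(C)C)[C@@H](O[Si](CC)(CC)CC)C[C@H](C)[C@H]1C[C@H]1C(P(=O)(OCC)OCC)C(=O)O[Si](CC)(CC)CC | intermediate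
38 | C8 triethylsilyl ether, alkynylsilane phosphono acid | CC(=O)OC[C@@H](CCC=C(C)C)[C@H](C#C[Si](C)(C)C)[C@@H](O[Si](CC)(CC)CC)C[C@H](C)[C@H]1C[C@H]1C(P(=O)(OCC)OCC)C(=O)O | intermediate
39 | bromoalkyne phosphono acid | CC(=O)OC[C@@H](CCC=C(C)C)[C@H](C#CBr)[C@@H](O[Si](CC)(CC)CC)C[C@H](C)[C@H]1C[C@H]1C(P(=O)(OCC)OCC)C(=O)O | intermediate
40 | bromomethyl ketone phosphono acid (seco acid) | CC(=O)OC[C@@H](CCC=C(C)C)[C@H](C(=O)CBr)[C@@H](O[Si](CC)(CC)CC)C[C@H](C)[C@H]1C[C@H]1C(P(=O)(OCC)OCC)C(=O)O | intermediate
41 | eleven-membered keto phosphonate macrolactone, C8 triethylsilyl ether | CC(=O)OC[C@@H](CCC=C(C)C)[C@@H]1C(=O)COC(=O)C(P(=O)(OCC)OCC)[C@@H]2C[C@@H]2[C@@H](C)C[C@@H]1O[Si](CC)(CC)CC | intermediate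
42 | C8-O-triethylsilyl ether of the target | CC(=O)OC[C@@H](CCC=C(C)C)[C@@H]1C2=C(C(=O)OC2)[C@@H]2C[C@@H]2[C@@H](C)C[C@@H]1O[Si](CC)(CC)CC | intermediate
43 | CNP0267808.2 | CC(=O)OC[C@@H](CCC=C(C)C)[C@@H]1C2=C(C(=O)OC2)[C@@H]2C[C@@H]2[C@@H](C)C[C@@H]1O | target

**Step count**

Total step count: 25.
Longest linear sequence: 16 steps (steps 3–11, then 19–25).

**Steps most likely to fail**

Step 24. The transannular attack may be slow. The lactone ester has to turn from its s-trans to its s-cis arrangement inside the eleven-membered ring, and the C8 silyl ether crowds the ketone. A slow olefination leaves time for E1cB loss of the silyloxy group or epimerisation at C1. The fallback changes the substrate and the order of the last two operations.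
- It sets out from 41, which is desilylated first with buffered HF·pyridine to the C8-hydroxy keto phosphonate macrolactone F1.
- In this compound the ketone is less shielded, lithium can bridge the C8 hydroxyl and the C2 carbonyl, and hydroxide is a much poorer leaving group than silanolate.
- The amine cannot form the alkoxide that a retro-aldol would need.
- LiCl/i-Pr2NEt olefination of this hydroxy ketone then comes back to the route at 43.

Step 23. Intermolecular alkylation (oligomerisation) may outrun closure of the strained medium ring. The fallback activates the acyl end instead of the alkyl end.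
- It sets out from 40, which is treated with a large excess of HCO2Na in DMF to give the formyloxymethyl ketone seco acid F2.
- The formate is cleaved selectively with KHCO3 in aqueous MeOH at 0 °C, where the acetate survives, giving the hydroxymethyl ketone seco acid F3.
- Shiina macrolactonisation (2-methyl-6-nitrobenzoic anhydride, DMAP, CH2Cl2, slow addition) comes back to the route at 41.

Step 19. The anti/syn selectivity of the cyclic transition state may erode, because the aldehyde has no α-branch and the propargylic substituent is unusually large. The fallback sets C8 by reagent control.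
- It sets out from 36, taken as the mixture of C8 epimers.
- Oxidation with Dess–Martin periodinane/NaHCO3 gives the C8 ketone F4.
- Corey–Bakshi–Shibata reduction follows, with the (R)-methyl oxazaborolidine and catecholborane in toluene at −78 °C. The branched C1 side acts as the large group, and catecholborane spares the alkene.
- The reduction should return the (8S)-alcohol and so comes back to the route at 36.

**Further compounds**

F1 | step 24 | C8-hydroxy eleven-membered keto phosphonate macrolactone | CC(=O)OC[C@@H](CCC=C(C)C)[C@@H]1C(=O)COC(=O)C(P(=O)(OCC)OCC)[C@@H]2C[C@@H]2[C@@H](C)C[C@@H]1O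
F2 | step 23 | formyloxymethyl ketone seco acid | CC(=O)OC[C@@H](CCC=C(C)C)[C@H](C(=O)COC=O)[C@@H](O[Si](CC)(CC)CC)C[C@H](C)[C@H]1C[C@H]1C(P(=O)(OCC)OCC)C(=O)O
F3 | step 23 | hydroxymethyl ketone seco acid | CC(=O)OC[C@@H](CCC=C(C)C)[C@H](C(=O)CO)[C@@H](O[Si](CC)(CC)CC)C[C@H](C)[C@H]1C[C@H]1C(P(=O)(OCC)OCC)C(=O)O
F4 | step 19 | C8 ketone derived from 36 | CC(=O)OC[C@@H](CCC=C(C)C)[C@H](C#C[Si](C)(C)C)C(=O)C[C@H](C)[C@H]1C[C@H]1C(P(=O)(OCC)OCC)C(=O)OC(C)(C)C
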